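Ring A is closed last, on a finished ring B, by a formal [4+2] annulation that inserts the C2–C3 unit between the two quaternary carbons C4 and C10. The lithium enolate of a C18→O6 γ-lactone attacks vinyltriphenylphosphonium bromide through C4 (C3–C4), and the ylide so formed olefinates the neopentyl C1 aldehyde on C10 (C1=C2). The step exploits the unfunctionalised C1–C2–C3 edge of ring A and the 1,4-relationship of O6 and C18: tied as a trans-fused lactone, it shields one enolate face and fixes C4. The precursor is a monocyclic ring-B lactone aldehyde built from a quinone monoketal by enantioselective conjugate addition.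

Key step: step 10

Remark on the chemistry: labdane numbering is used for all intermediates (ring A = C1–C5 and C10, ring B = C5–C10, side chain C11–C16, C17 on C8, C18 = oxygenated carbon on C4, C19 = methyl on C4, C20 = methyl on C10). Dienone 1 is taken as commercially available. C4 is a mixture of epimers from step 6 to step 9; this is harmless because C4 is enolised in step 10.

Step 1
Reactants: 1 4,4-dimethoxycyclohexa-2,5-dien-1-one; 2 2-(2-bromoethyl)-2-methyl-1,3-dioxolane
Product: 4 (S)-4,4-dimethoxy-5-[2-(2-methyl-1,3-dioxolan-2-yl)ethyl]cyclohex-2-en-1-one, via zinc enolate 3 (not isolated)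
Conditions: 2, Mg, THF; ZnCl2 (0.5 equiv), 1,4-dioxane, filtration; then 1, Cu(OTf)2 (2 mol %), binaphthol-derived (R,S,S)-phosphoramidite ligand (4 mol %), toluene, −25 °C; aq. NH4Cl
Reagents that add atoms: none
Why: Copper–phosphoramidite-catalysed asymmetric conjugate addition of a dialkylzinc to a symmetrical cyclohexadienone monoketal (desymmetrisation) should select one enantiotopic enone face and so set C9; the antipodal ligand is used if the sense of induction proves opposite, and the zinc enolate is simply protonated so that the second enone survives.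

Step 2
Reactants: 4 (S)-4,4-dimethoxy-5-[2-(2-methyl-1,3-dioxolan-2-yl)ethyl]cyclohex-2-en-1-one
Product: 6 4,4-dimethoxy-6-methyl-5-[2-(2-methyl-1,3-dioxolan-2-yl)ethyl]cyclohex-2-en-1-one (methyl trans to the side chain), via lithium dienolate 5 (not isolated)
Conditions: LiN(iPr)2, THF, −78 °C; MeI, −78 → −20 °C
Reagents that add atoms: iodomethane, CI
Why: Enolate alkylation: deprotonation can occur only at C10 (the ketal carbon C8 has no hydrogen), and the cross-conjugated dienolate should be methylated trans to the C9 chain, a configuration that is erased again in step 3.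

Step 3
Reactants: 6 4,4-dimethoxy-6-methyl-5-[2-(2-methyl-1,3-dioxolan-2-yl)ethyl]cyclohex-2-en-1-one
Product: 8 6-(benzyloxymethyl)-4,4-dimethoxy-6-methyl-5-[2-(2-methyl-1,3-dioxolan-2-yl)ethyl]cyclohex-2-en-1-one (CH2OBn trans and CH3 cis to the side chain), via lithium dienolate 7 (not isolated)
Conditions: LiN(iPr)2, THF, −78 → −40 °C; DMPU, BnOCH2Cl, −78 → 0 °C
Reagents that add atoms: benzyl chloromethyl ether, ClCOCc1ccccc1
Why: Enolate alkylation forming quaternary C10: in the flat dienolate the C9 chain sits pseudo-axial to avoid allylic 1,2-strain with the C10 methyl, so the chloromethyl ether should enter from the opposite face and place the future C1 trans to C11 and C20 cis to it.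

Step 4
Reactants: 8 6-(benzyloxymethyl)-4,4-dimethoxy-6-methyl-5-[2-(2-methyl-1,3-dioxolan-2-yl)ethyl]cyclohex-2-en-1-one
Product: 10 6-(benzyloxymethyl)-4,4-dimethoxy-6-methyl-5-[2-(2-methyl-1,3-dioxolan-2-yl)ethyl]cyclohex-1-en-1-yl trifluoromethanesulfonate, via lithium enolate 9 (not isolated)
Conditions: LiBH(s-Bu)3, THF, −78 °C; PhNTf2, −78 → 0 °C
Reagents that add atoms: N-phenylbis(trifluoromethanesulfonimide), O=S(=O)(N(c1ccccc1)S(=O)(=O)C(F)(F)F)C(F)(F)F
Why: Conjugate reduction with a bulky trialkylborohydride delivers hydride to C7, and the regiodefined C5=C6 enolate is trapped on oxygen by the triflimide (reductive enol triflate formation); no stereocenter is formed.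

Step 5
Reactants: 10 cyclohexenyl triflate; 11 isopropenylboronic acid pinacol ester
Product: 12 1-(benzyloxymethyl)-3,3-dimethoxy-1-methyl-2-[2-(2-methyl-1,3-dioxolan-2-yl)ethyl]-6-(prop-1-en-2-yl)cyclohex-5-ene (ring-B diene; C4 with C18 and C19 attached at C5)
Conditions: Pd(PPh3)4 (5 mol %), K3PO4, 1,4-dioxane/H2O, 80 °C
Reagents that add atoms: none
Why: Suzuki–Miyaura coupling of an alkenyl triflate with an alkenylboronate attaches C4 with its two one-carbon substituents; no stereocenter is formed.

Step 6
Reactants: 12 ring-B diene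
Product: 14 C6,C18-diol (cyclohexanol carrying a 1-hydroxypropan-2-yl group at C5; H5 and 6-OH cis to each other and trans to C20; C4 epimers), via cyclic borane 13 (not isolated)
Conditions: BH3·THF (3 equiv), THF, 0 → 23 °C; NaOH, H2O2, 0 → 23 °C
Reagents that add atoms: hydrogen peroxide, OO
Why: Double hydroboration–oxidation: boron goes to the less substituted carbons C18 and C6, and syn addition to the ring alkene from the face opposite the axial C10 methyl and the axial C8 methoxy group should place H5 and O6 cis to each other and trans to C20, which sets C5 and C6.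

Step 7
Reactants: 14 C6,C18-diol
Product: 17 benzyl ether lactone (C18→O6 γ-lactone trans-fused to ring B; C4 epimers; C10 bears CH3 and CH2OBn), via hydroxy aldehyde 15 (not isolated), via lactol 16 (not isolated)
Conditions: TEMPO (20 mol %), PhI(OAc)2 (2.5 equiv), NaHCO3, CH2Cl2, 23 °C
Reagents that add atoms: none
Why: Oxoammonium (TEMPO) oxidation selects the primary C18 alcohol, the aldehyde is captured by the C6 hydroxyl as the five-membered lactol and oxidised on to the lactone (oxidative lactonisation of a 1,4-diol); the ring fusion is trans because C4 and O6 are trans-diequatorial on ring B.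

Step 8
Reactants: 17 benzyl ether lactone
Product: 18 hydroxy lactone (C10 bears CH3 and CH2OH)
Conditions: H2 (1 atm), Pd(OH)2/C, EtOAc, 23 °C
Reagents that add atoms: none
Why: Hydrogenolysis of the benzyl ether frees the neopentyl C1 alcohol; no alkene is present, and the ketals and lactone are inert under neutral conditions.

Step 9
Reactants: 18 hydroxy lactone
Product: 19 lactone aldehyde (C10 bears CH3 and CHO)
Conditions: Dess–Martin periodinane, NaHCO3, CH2Cl2, 0 → 23 °C
Reagents that add atoms: none
Why: Buffered Dess–Martin oxidation of the primary alcohol spares both ketals, and the aldehyde cannot epimerise because C10 is quaternary.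

Step 10
Reactants: 19 lactone aldehyde; 20 vinyltriphenylphosphonium bromide
Product: 23 tricyclic alkene lactone (ring A closed with C1=C2; 18,6-olide; C8 dimethyl ketal), via lithium lactone enolate 21 (not isolated), via phosphorus ylide 22 (not isolated)
Conditions: lithium 2,2,6,6-tetramethylpiperidide (1.1 equiv), THF, −78 °C; 20 (1.5 equiv), DMPU, −78 → 23 °C; then 50 °C
Reagents that add atoms: none
Why: The hindered amide, which has no β-hydride and cannot add to the aldehyde, removes the C4 proton of the lactone; the enolate adds through C4 to the terminal carbon of the vinylphosphonium salt (C3–C4), and the non-stabilised ylide so formed at C2 attacks the C1 aldehyde and collapses through an oxaphosphetane to the cis C1=C2 alkene and Ph3PO. The closest known reaction type is the cycloalkene synthesis from vinylphosphonium salts, conjugate addition of a carbanion followed by intramolecular Wittig olefination. Ring A closes as a six-membered ring by attack of the ylide carbon on the carbonyl carbon, a 6-exo-trig closure with respect to C=O. The one new stereocenter, quaternary C4, is set in the intermolecular step: the lactone ring holds C18 toward O6, C10 with its axial methyl C20 covers one face of the planar enolate, and the salt should enter from the H5 face, so that C3 ends cis to H5 and the C19 methyl cis to C20. The step needs C-alkylation at C4 ahead of any enolate–aldehyde condensation, which the non-enolisable neopentyl aldehyde and the low-temperature enolate formation should secure; the gauche arrangement of the C4–C3–C2 arm and the equatorial C1 aldehyde about C5–C10 then allows a chair-like closure.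

Step 11
Reactants: 23 tricyclic alkene lactone
Product: 24 saturated tricyclic lactone (C8 dimethyl ketal)
Conditions: H2 (1 atm), Pd/C, EtOAc, 23 °C
Reagents that add atoms: none
Why: Heterogeneous hydrogenation of the cis-disubstituted C1=C2 bond, the only alkene in the molecule; no stereocenter is formed.

Step 12
Reactants: 24 saturated tricyclic lactone
Product: 25 keto lactone (C8 ketone; side-chain dioxolane intact)
Conditions: oxalic acid, wet SiO2, CH2Cl2, 23 °C
Reagents that add atoms: water, O
Why: Chemoselective ketal hydrolysis: an acyclic dimethyl ketal is cleaved far faster than a 1,3-dioxolane under mild acid, so only the C8 ketone should be released.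

Step 13
Reactants: 25 keto lactone
Product: 27 alkenyl triflate (C7=C8 with OTf on C8), via potassium enolate 26 (not isolated)
Conditions: KN(SiMe3)2, THF, −78 °C; N-(5-chloropyridin-2-yl)bis(trifluoromethanesulfonimide), −78 °C
Reagents that add atoms: N-(5-chloropyridin-2-yl)bis(trifluoromethanesulfonimide), O=S(=O)(N(c1ccc(Cl)cn1)S(=O)(=O)C(F)(F)F)C(F)(F)F
Why: Kinetic enol triflate formation: deprotonation should occur at the C7 methylene (C9 is a hindered methine next to quaternary C10), and the pseudo-equatorial C6–O bond of the rigid trans-lactone lies near the nodal plane of the enolate, which disfavours E1cB loss of the carboxylate before O-triflation.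

Step 14
Reactants: 27 alkenyl triflate
Product: 28 labd-7-ene 18,6-lactone with the side-chain dioxolane (C17 methyl on C8)
Conditions: MeZnCl, Pd(PPh3)4 (5 mol %), THF, 0 → 23 °C
Reagents that add atoms: methylzinc chloride, C[Zn]Cl
Why: Negishi coupling of the alkenyl triflate under zerovalent palladium catalysis replaces OTf by the C17 methyl with the double bond held at C7=C8; room temperature should keep the allylic C6–O bond from ionising.

Step 15
Reactants: 28 labd-7-ene 18,6-lactone
Product: 30 keto diol (6-OH and 18-OH free; side-chain methyl ketone), via diol ketal 29 (not isolated)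
Conditions: LiAlH4, THF, 0 °C; aq. potassium sodium tartrate; then PPTS, acetone/H2O, 40 °C
Reagents that add atoms: water, O
Why: Ester reduction then ketal hydrolysis: LiAlH4 opens the lactone to the C6/C18 diol without touching the trisubstituted alkene or the dioxolane, and mild acid-catalysed transketalisation then frees the methyl ketone while sparing the allylic alcohol.

Step 16
Reactants: 30 keto diol; 31 trimethyl phosphonoacetate
Product: 32 methyl (2E)-5-[(1R,4R,4aS,5S,8aS)-4-hydroxy-5-(hydroxymethyl)-2,5,8a-trimethyl-1,4,4a,5,6,7,8,8a-octahydronaphthalen-1-yl]-3-methylpent-2-enoate (CNP0149445.1)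
Conditions: NaH, 31, THF, 0 °C; then 30, 0 → 50 °C
Reagents that add atoms: none
Why: Horner–Wadsworth–Emmons olefination of the methyl ketone with the preformed sodium phosphonate, which is not basic enough to deprotonate the free hydroxyls; the longer C12 chain should prefer the position trans to the ester, so the E enoate should predominate, and the minor Z isomer is to be removed by chromatography.

Compound list

1 | 4,4-dimethoxycyclohexa-2,5-dien-1-one | COC1(OC)C=CC(=O)C=C1 | starting material
2 | 2-(2-bromoethyl)-2-methyl-1,3-dioxolane | CC1(CCBr)OCCO1 | starting material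
3 | alkylzinc dienolate formed by conjugate addition to 1 | CC4(OCCO4)CC[C@@H]1C(OC)(OC)C=CC(O[Zn]CCC5(C)OCCO5)=C1 | intermediate (not isolated)
4 | (S)-4,4-dimethoxy-5-[2-(2-methyl-1,3-dioxolan-2-yl)ethyl]cyclohex-2-en-1-one | CC4(OCCO4)CC[C@@H]1C(OC)(OC)C=CC(=O)C1 | intermediate
5 | lithium dienolate of 4 (C5 oxygen, C5=C10) | CC4(OCCO4)CC[C@@H]1C(OC)(OC)C=CC(O[Li])=C1 | intermediate (not isolated)
6 | 4,4-dimethoxy-6-methyl-5-[2-(2-methyl-1,3-dioxolan-2-yl)ethyl]cyclohex-2-en-1-one, methyl trans to the side chain | CC4(OCCO4)CC[C@@H]1C(OC)(OC)C=CC(=O)[C@H]1C | intermediate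
7 | lithium dienolate of 6 | CC4(OCCO4)CC[C@@H]1C(OC)(OC)C=CC(O[Li])=C1C | intermediate (not isolated)
8 | 6-(benzyloxymethyl)-4,4-dimethoxy-6-methyl-5-[2-(2-methyl-1,3-dioxolan-2-yl)ethyl]cyclohex-2-en-1-one, CH2OBn trans and CH3 cis to the side chain | CC4(OCCO4)CC[C@@H]1C(OC)(OC)C=CC(=O)[C@@]1(C)COCc5ccccc5 | intermediate
9 | lithium enolate from conjugate reduction of 8 (C5=C6) | CC4(OCCO4)CC[C@@H]1C(OC)(OC)CC=C(O[Li])[C@@]1(C)COCc5ccccc5 | intermediate (not isolated)
10 | cyclohexenyl triflate (C5=C6, OTf on C5) | CC4(OCCO4)CC[C@@H]1C(OC)(OC)CC=C(OS(=O)(=O)C(F)(F)F)[C@@]1(C)COCc5ccccc5 | intermediate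
11 | isopropenylboronic acid pinacol ester | CC(=C)B1OC(C)(C)C(C)(C)O1 | starting material
12 | ring-B diene (isopropenyl on C5, C5=C6) | CC4(OCCO4)CC[C@@H]1C(OC)(OC)CC=C(C(C)=C)[C@@]1(C)COCc5ccccc5 | intermediate
13 | cyclic borane (borolane through C6, B, C18, C4, C5; C4 epimers) | CC4(OCCO4)CC[C@@H]1C(OC)(OC)C[C@H]3BCC(C)[C@@H]3[C@@]1(C)COCc5ccccc5 | intermediate (not isolated)
14 | C6,C18-diol (H5 and 6-OH cis, both trans to C20; C4 epimers) | CC4(OCCO4)CC[C@@H]1C(OC)(OC)C[C@@H](O)[C@H](C(C)CO)[C@@]1(C)COCc5ccccc5 | intermediate
15 | C18 hydroxy aldehyde (C4 epimers) | CC4(OCCO4)CC[C@@H]1C(OC)(OC)C[C@@H](O)[C@H](C(C)C=O)[C@@]1(C)COCc5ccccc5 | intermediate (not isolated)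
16 | lactol (C18 hemiacetal with O6) | CC4(OCCO4)CC[C@@H]1C(OC)(OC)C[C@H]3OC(O)C(C)[C@@H]3[C@@]1(C)COCc5ccccc5 | intermediate (not isolated)
17 | benzyl ether lactone (trans-fused C18→O6 γ-lactone; C4 epimers) | CC4(OCCO4)CC[C@@H]1C(OC)(OC)C[C@H]3OC(=O)C(C)[C@@H]3[C@@]1(C)COCc5ccccc5 | intermediate
18 | hydroxy lactone (C1 as CH2OH on C10) | CC4(OCCO4)CC[C@@H]1C(OC)(OC)C[C@H]3OC(=O)C(C)[C@@H]3[C@@]1(C)CO | intermediate
19 | lactone aldehyde (C1 as CHO on C10) | CC4(OCCO4)CC[C@@H]1C(OC)(OC)C[C@H]3OC(=O)C(C)[C@@H]3[C@@]1(C)C=O | intermediate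
20 | vinyltriphenylphosphonium bromide | C=C[P+](c1ccccc1)(c1ccccc1)c1ccccc1.[Br-] | starting material
21 | lithium enolate of lactone 19 (C4=C18) | CC4(OCCO4)CC[C@@H]1C(OC)(OC)C[C@H]3OC(O[Li])=C(C)[C@@H]3[C@@]1(C)C=O | intermediate (not isolated)
22 | phosphorus ylide after conjugate addition (C4 quaternary, C2=PPh3) | CC4(OCCO4)CC[C@@H]1C(OC)(OC)C[C@H]3OC(=O)[C@@](C)(CC=P(c5ccccc5)(c5ccccc5)c5ccccc5)[C@@H]3[C@@]1(C)C=O | intermediate (not isolated)
23 | tricyclic alkene lactone (C1=C2; 18,6-olide; C8 dimethyl ketal) | CC4(OCCO4)CC[C@@H]1C(OC)(OC)C[C@@H](O3)[C@@H]2[C@@](C)(C3=O)CC=C[C@@]12C | intermediate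
24 | saturated tricyclic lactone (C8 dimethyl ketal) | CC4(OCCO4)CC[C@@H]1C(OC)(OC)C[C@@H](O3)[C@@H]2[C@@](C)(C3=O)CCC[C@@]12C | intermediate
25 | keto lactone (C8 ketone) | CC4(OCCO4)CC[C@@H]1C(=O)C[C@@H](O3)[C@@H]2[C@@](C)(C3=O)CCC[C@@]12C | intermediate
26 | potassium enolate of 25 (C7=C8) | CC4(OCCO4)CC[C@@H]1C(O[K])=C[C@@H](O3)[C@@H]2[C@@](C)(C3=O)CCC[C@@]12C | intermediate (not isolated)
27 | alkenyl triflate (C7=C8, OTf on C8) | CC4(OCCO4)CC[C@@H]1C(OS(=O)(=O)C(F)(F)F)=C[C@@H](O3)[C@@H]2[C@@](C)(C3=O)CCC[C@@]12C | intermediate
28 | labd-7-ene 18,6-lactone with side-chain dioxolane | CC4(OCCO4)CC[C@@H]1C(C)=C[C@@H](O3)[C@@H]2[C@@](C)(C3=O)CCC[C@@]12C | intermediate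
29 | 6,18-diol with side-chain dioxolane | CC4(OCCO4)CC[C@@H]1C(C)=C[C@@H](O)[C@@H]2[C@@](C)(CO)CCC[C@@]12C | intermediate (not isolated)
30 | keto diol (C13 methyl ketone; 6-OH and 18-OH) | CC(=O)CC[C@@H]1C(C)=C[C@@H](O)[C@@H]2[C@@](C)(CO)CCC[C@@]12C | intermediate
31 | trimethyl phosphonoacetate | COC(=O)CP(=O)(OC)OC | starting material
32 | methyl (2E)-5-[(1R,4R,4aS,5S,8aS)-4-hydroxy-5-(hydroxymethyl)-2,5,8a-trimethyl-1,4,4a,5,6,7,8,8a-octahydronaphthalen-1-yl]-3-methylpent-2-enoate | COC(=O)/C=C(\C)CC[C@@H]1C(C)=C[C@@H](O)[C@@H]2[C@@](C)(CO)CCC[C@@]12C | target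

Total step count: 16. Longest linear sequence: 16 steps (1 → 32); compounds 2, 11, 20 and 31 are commercial.

Steps most likely to fail

Step 10. The conjugate addition of the hindered tertiary enolate to the sparingly soluble phosphonium salt may be slow, which would let the enolate condense with the free aldehyde, or the ylide may fail to close the trans-fused ring. The fallback sets out from aldehyde 19 and keeps both bond formations in one operation but changes the acceptor and the ring-closing event. The lithium enolate (same base) is treated with phenyl vinyl sulfone, and the α-sulfonyl carbanion formed by addition at C3 closes onto the C1 aldehyde. The alkoxide is trapped in the same flask with Ac2O to give the ring-A acetoxy sulfone F1 (C1 and C2 epimers). Reductive elimination with SmI2 in THF/DMPU (Julia-type olefination) then gives the C1=C2 alkene and returns to the route at 23.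

Step 13. The C7 enolate may expel the C6 carboxylate (E1cB opening of the lactone to a C6=C7 enone acid) faster than it is triflated. The fallback sets out from ketone 25 and avoids any enolate. Condensation with hydrazine hydrate (Et3N, EtOH) gives the hydrazone F2. Iodine and 1,1,3,3-tetramethylguanidine in THF (Barton vinyl iodide synthesis) convert it into the alkenyl iodide F3, with loss of the less hindered C7 proton. The Negishi methylation of step 14 (MeZnCl, Pd(PPh3)4), applied to F3, returns to the route at 28.

Step 4. The hydride may be delivered to the carbonyl (1,2-reduction) because C7 is flanked by the ketal carbon. The fallback sets out from enone 8 and separates the two events. Hydrogenation of the C6=C7 bond with H2 and RhCl(PPh3)3 in benzene, a homogeneous catalyst that leaves the benzyl ether, gives the saturated ketone F4. Deprotonation at C6, the only α-methylene, with KN(SiMe3)2 and O-triflation with PhNTf2 returns to the route at 10.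

Further compounds
F1 | step 10 | ring-A acetoxy sulfone (1-acetoxy-2-phenylsulfonyl tricyclic 18,6-lactone; C1 and C2 epimers) | CC4(OCCO4)CC[C@@H]1C(OC)(OC)C[C@@H](O3)[C@@H]2[C@@](C)(C3=O)CC(S(=O)(=O)c5ccccc5)C(OC(C)=O)[C@@]12C
F2 | step 13 | hydrazone of keto lactone 25 | CC4(OCCO4)CC[C@@H]1C(=NN)C[C@@H](O3)[C@@H]2[C@@](C)(C3=O)CCC[C@@]12C
F3 | step 13 | alkenyl iodide (C7=C8, iodine on C8) | CC4(OCCO4)CC[C@@H]1C(I)=C[C@@H](O3)[C@@H]2[C@@](C)(C3=O)CCC[C@@]12C
F4 | step 4 | 2-(benzyloxymethyl)-4,4-dimethoxy-2-methyl-3-[2-(2-methyl-1,3-dioxolan-2-yl)ethyl]cyclohexan-1-one | CC4(OCCO4)CC[C@@H]1C(OC)(OC)CCC(=O)[C@@]1(C)COCc5ccccc5
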